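Locants: ring A is the quinone (C1=O flanked by C2–CH3 and C6–chain, C4=O). The chain C1'–C8' runs from C6. Ring B is the butenolide (C9'–O, C10'=C11', lactone C=O on C11'), and C12'–C16' is the homoprenyl tail.
Retrosynthesis cuts, in order: the two ring A carbonyls (back to a 1,4-dimethoxyarene), the C1'–C6 bond, the lactone C–O and the C10'=C11' alkene of ring B, and the C9'–O bond. C10' is then traced to the C10=C11 alkene of (2E,6E)-farnesyl acetate.
Forward: farnesyl acetate is trimmed to the C1'–C10' aldehyde, C9' is oxygenated, and a Z-olefination adds C11'–C16' with the ester. Ring B then closes by lactonisation, ring A is joined as its aryl bromide, and ring A is oxidised last.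
Stereochemistry: C9' (R) comes from L-proline-catalysed α-aminoxylation. Both E alkenes are bought with farnesyl acetate and never touched. The ring B alkene comes from a Z-selective olefination and is locked by the ring.
Enabling feature: C1' is the open CH2 end of the allyl triad C1'–C2'=C3', whose other end C3' is fully substituted. C6 of ring A lies ortho to O1, whose other ortho carbon (C2) bears methyl and whose para carbon (C4) bears oxygen, so phenol-directed bromination marks C6 alone.
Both carbons are electrophiles in their stable forms: the allylic acetate stands in for the biosynthetic diphosphate, and the ring carbon is an aryl bromide. They are joined by two cathode electrons under nickel catalysis, without base or carbanion, so ring B and C9'–H survive.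

Key step: step 9

Remark: the stereocentre of the given SMILES (C9', γ-carbon of ring B) is read as R.

Step 1
Reactants: 1 (2E,6E)-farnesyl acetate
Product: 2 (2E,6E)-10-bromo-11-hydroxy-3,7,11-trimethyldodeca-2,6-dien-1-yl acetate (racemic at C10)
Conditions: NBS (1.1 equiv), THF–H2O, 0 °C
Reagents that add atoms: N-bromosuccinimide O=C1CCC(=O)N1Br; water O
Why: Terminal-selective bromohydrin formation of a polyprenyl chain in aqueous medium, where the exposed and most electron-rich C10=C11 alkene takes up bromine first, the C2=C3 alkene is deactivated by the allylic acetate and water opens the bromonium ion at the tertiary carbon (Markovnikov); the racemic C10 centre is destroyed in step 3.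

Step 2
Reactants: 2 bromohydrin
Product: 3 (2E,6E)-9-(3,3-dimethyloxiran-2-yl)-3,7-dimethylnona-2,6-dien-1-yl acetate (10,11-epoxyfarnesyl acetate, racemic)
Conditions: DBU (1.2 equiv), THF, rt
Reagents that add atoms: none
Why: Intramolecular Williamson (halohydrin) ring closure, in which the non-nucleophilic amidine base in an aprotic solvent should leave the allylic acetate intact, as a carbonate base in methanol would not.

Step 3
Reactants: 3 epoxide
Product: 4 (2E,6E)-3,7-dimethyl-10-oxodeca-2,6-dien-1-yl acetate
Conditions: H5IO6 (1.2 equiv), THF–Et2O, 0 °C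
Reagents that add atoms: none
Why: Periodic acid hydrates the trisubstituted epoxide and cleaves the glycol in the same operation (Malaprade-type cleavage), which should release acetone and the C10' aldehyde without touching the two E alkenes or the acetate.

Step 4
Reactants: 5 ethyl 2-(diphenoxyphosphoryl)acetate; 6 5-bromo-2-methylpent-2-ene
Product: 7 ethyl 2-(diphenoxyphosphoryl)-6-methylhept-5-enoate (racemic)
Conditions: NaH, DMSO, rt; then 6, NaI (cat.), 50 °C
Reagents that add atoms: none
Why: SN2 alkylation of the stabilised phosphonoacetate anion, the standard way to α-substituted diaryl phosphonoacetates; the stereocentre formed is erased on deprotonation in step 5.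

Step 5
Reactants: 4 aldehyde; 7 phosphonate
Product: 9 ethyl (2Z,4R,6E,10E)-12-acetoxy-4-(anilinooxy)-6,10-dimethyl-2-(4-methylpent-3-en-1-yl)dodeca-2,6,10-trienoate, via aminoxy aldehyde 8 (not isolated)
Conditions: L-proline (20 mol %), PhNO (1.0 equiv), MeCN, −20 °C; then transferred into 7/NaH, THF, −78 to 0 °C
Reagents that add atoms: nitrosobenzene O=Nc1ccccc1
Why: Sequential organocatalytic α-aminoxylation and Horner–Wadsworth–Emmons olefination, in which the E-enamine of 4 and L-proline is attacked at carbon by the oxygen of nitrosobenzene held on one face by the carboxylic acid proton (this sets C9' as R), and the diaryl phosphonate (Ando variant) should then give the Z-enoate under kinetic control at low temperature before 8 can epimerise.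

Step 6
Reactants: 9 anilinooxy Z-enoate
Product: 11 (2E,6E)-3,7-dimethyl-8-[(2R)-4-(4-methylpent-3-en-1-yl)-5-oxo-2,5-dihydrofuran-2-yl]octa-2,6-dien-1-yl acetate, via hydroxy ester 10 (not isolated)
Conditions: Zn dust, AcOH–THF (1:4), rt
Reagents that add atoms: none
Why: Reductive N–O cleavage by zinc in acetic acid frees the C9' hydroxyl, which lies cis to the ester across the Z alkene and lactonises spontaneously (5-exo-trig acyl substitution) without breaking the C9'–O bond, so the R configuration is kept and any E-enoate stays open-chain and separable.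

Step 7
Reactants: 12 4-methoxy-2-methylphenol
Product: 13 2-bromo-4-methoxy-6-methylphenol
Conditions: NBS (1.0 equiv), i-Pr2NH (10 mol %), CH2Cl2, 0 °C
Reagents that add atoms: N-bromosuccinimide O=C1CCC(=O)N1Br
Why: Amine-catalysed ortho-bromination of a phenol (electrophilic aromatic substitution), in which the hydrogen-bonded N-bromoamine delivers bromine next to the hydroxyl, where only C6 is open because C2 bears methyl and C4 bears methoxy.

Step 8
Reactants: 13 bromophenol
Product: 14 1-bromo-2,5-dimethoxy-3-methylbenzene
Conditions: MeI, K2CO3, acetone, reflux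
Reagents that add atoms: iodomethane CI
Why: Williamson ether synthesis masks O1 so that neither an acidic proton nor a phenoxide nucleophile is present during the coupling.

Step 9
Reactants: 11 butenolide allylic acetate; 14 aryl bromide
Product: 15 (5R)-5-[(2E,6E)-8-(2,5-dimethoxy-3-methylphenyl)-2,6-dimethylocta-2,6-dien-1-yl]-3-(4-methylpent-3-en-1-yl)furan-2(5H)-one
Conditions: 14 (1.5 equiv), NiBr2(bpy) (10 mol %), Bu4NBF4, DMF, undivided cell, Zn anode, Ni-foam cathode, constant current, ca. 2.2 F/mol, rt, Ar
Reagents that add atoms: none
Why: Cathodic reduction of NiBr2(bpy) gives zerovalent nickel, which inserts into the C–Br bond of 14; a further electron turns the aryl divalent nickel bromide into an aryl monovalent nickel species, this ionises the allylic acetate of 11 to an aryl(η3-allyl) trivalent nickel complex, and reductive elimination forms the C1'–C6 bond while zinc ions from the anode take up bromide and acetate. The closest known reaction type is the nickel-catalysed reductive cross-electrophile coupling of aryl halides with allylic acetates, run at a cathode with a sacrificial anode or with zinc powder, which covers 3,3-disubstituted (prenyl-type) acetates. No ring is closed and no stereocentre is formed; C9' is only carried through. Cross- over homo-coupling is needed and is secured by the two different leaving groups, which are activated by nickel in different oxidation states, and by an excess of the cheap partner 14. Attack at C1' rather than C3' and retention of the E geometry at C2'=C3' are secured by the substrate itself, because C3' is fully substituted, so the aryl group is delivered to the open CH2 terminus and the syn–anti exchange that would scramble the alkene would need a σ-bond from nickel to a tertiary carbon. Chemoselectivity is secured because the working potential lies well positive of the reduction of the α-alkylated butenolide, the medium holds neither base nor carbanion so the acidic C9'–H is not removed, and the lactone C9'–O bond, although allylic, belongs to an electron-poor enoate that does not ionise.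

Step 10
Reactants: 15 dimethoxyarene
Product: 16 yezoquinolide, 2-methyl-6-{(2E,6E)-3,7-dimethyl-8-[(2R)-4-(4-methylpent-3-en-1-yl)-5-oxo-2,5-dihydrofuran-2-yl]octa-2,6-dien-1-yl}cyclohexa-2,5-diene-1,4-dione
Conditions: (NH4)2Ce(NO3)6 (2.5 equiv), MeCN–H2O, 0 °C, short contact time
Reagents that add atoms: water O
Why: Oxidative demethylation of a 1,4-dimethoxyarene by tetravalent cerium (two one-electron oxidations, water attacks the two ipso carbons, methanol leaves), a reaction type established on polyprenylated hydroquinone ethers because the arene is oxidised far more easily than isolated trisubstituted alkenes or the butenolide, and the acidic medium does not enolise C9'.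

Compound list
1 | (2E,6E)-farnesyl acetate | CC(C)=CCC/C(C)=C/CC/C(C)=C/COC(C)=O | starting material
2 | (2E,6E)-10-bromo-11-hydroxy-3,7,11-trimethyldodeca-2,6-dien-1-yl acetate (racemic) | CC(C)(O)C(Br)CC/C(C)=C/CC/C(C)=C/COC(C)=O | intermediate
3 | (2E,6E)-9-(3,3-dimethyloxiran-2-yl)-3,7-dimethylnona-2,6-dien-1-yl acetate (racemic) | CC1(C)OC1CC/C(C)=C/CC/C(C)=C/COC(C)=O | intermediate
4 | (2E,6E)-3,7-dimethyl-10-oxodeca-2,6-dien-1-yl acetate | O=CCC/C(C)=C/CC/C(C)=C/COC(C)=O | intermediate
5 | ethyl 2-(diphenoxyphosphoryl)acetate | CCOC(=O)CP(=O)(Oc1ccccc1)Oc1ccccc1 | starting material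
6 | 5-bromo-2-methylpent-2-ene | CC(C)=CCCBr | starting material
7 | ethyl 2-(diphenoxyphosphoryl)-6-methylhept-5-enoate (racemic) | CCOC(=O)C(CCC=C(C)C)P(=O)(Oc1ccccc1)Oc1ccccc1 | intermediate
8 | (2E,6E,9R)-9-(anilinooxy)-3,7-dimethyl-10-oxodeca-2,6-dien-1-yl acetate (not isolated) | O=C[C@H](ONc1ccccc1)C/C(C)=C/CC/C(C)=C/COC(C)=O | intermediate
9 | ethyl (2Z,4R,6E,10E)-12-acetoxy-4-(anilinooxy)-6,10-dimethyl-2-(4-methylpent-3-en-1-yl)dodeca-2,6,10-trienoate | CCOC(=O)/C(CCC=C(C)C)=C\[C@H](ONc1ccccc1)C/C(C)=C/CC/C(C)=C/COC(C)=O | intermediate
10 | ethyl (2Z,4R,6E,10E)-12-acetoxy-4-hydroxy-6,10-dimethyl-2-(4-methylpent-3-en-1-yl)dodeca-2,6,10-trienoate (not isolated) | CCOC(=O)/C(CCC=C(C)C)=C\[C@H](O)C/C(C)=C/CC/C(C)=C/COC(C)=O | intermediate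
11 | (2E,6E)-3,7-dimethyl-8-[(2R)-4-(4-methylpent-3-en-1-yl)-5-oxo-2,5-dihydrofuran-2-yl]octa-2,6-dien-1-yl acetate | CC(C)=CCCC1=C[C@@H](C/C(C)=C/CC/C(C)=C/COC(C)=O)OC1=O | intermediate
12 | 4-methoxy-2-methylphenol | COc1ccc(O)c(C)c1 | starting material
13 | 2-bromo-4-methoxy-6-methylphenol | COc1cc(C)c(O)c(Br)c1 | intermediate
14 | 1-bromo-2,5-dimethoxy-3-methylbenzene | COc1cc(C)c(OC)c(Br)c1 | intermediate
15 | (5R)-5-[(2E,6E)-8-(2,5-dimethoxy-3-methylphenyl)-2,6-dimethylocta-2,6-dien-1-yl]-3-(4-methylpent-3-en-1-yl)furan-2(5H)-one | CC(C)=CCCC1=C[C@@H](C/C(C)=C/CC/C(C)=C/Cc2cc(OC)cc(C)c2OC)OC1=O | intermediate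
16 | yezoquinolide | CC(C)=CCCC1=C[C@@H](C/C(C)=C/CC/C(C)=C/CC2=CC(=O)C=C(C)C2=O)OC1=O | target

Total step count: 10. Longest linear sequence: 7 steps (1, 2, 3, 5, 6, 9, 10).

Steps most likely to fail

Step 9. Oxidative addition of the electron-rich, ortho-substituted bromide may be slow. Reductive dimerisation of the allyl partner, hydrodehalogenation, or partial E/Z scrambling at the allylnickel stage could then outrun the cross-coupling. The fallback sets out from 14 and comes back at 15. It replaces the union of two electrophiles by a polarity-matched, neutral Stille coupling. Bromine–lithium exchange on 14 (n-BuLi, THF, −78 °C) and quenching with Bu3SnCl give tributyl(2,5-dimethoxy-3-methylphenyl)stannane F1. F1 is coupled with 11 under the conditions known for allylic acetates (Pd(dba)2, LiCl, DMF, rt). This reaction type attacks the primary allyl terminus with retention of the alkene geometry and needs no base.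

Step 5. Three processes could erode configuration and geometry: base-induced epimerisation or N–O fragmentation of the unisolated aldehyde, a competing ene reaction of nitrosobenzene at the trisubstituted alkenes, and insufficient Z-selectivity with the branched phosphonate. The fallback sets out from 6 and from 4 (by way of 8) and comes back at 11. It forms C10'–C11' by an aldol addition and creates the alkene only after ring closure, so that no alkene geometry has to be controlled.
- Compound 6 alkylates the lithium enolate of tert-butyl acetate (LiN(i-Pr)2, THF–DMPU, −78 °C to rt) to give tert-butyl 6-methylhept-5-enoate F2.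
- The lithium enolate of F2 (2.2 equiv, THF, −78 °C) adds to 8, which is generated as in step 5 and taken up in THF after a cold aqueous wash. This gives tert-butyl (4R,6E,10E)-12-acetoxy-4-(anilinooxy)-3-hydroxy-6,10-dimethyl-2-(4-methylpent-3-en-1-yl)dodeca-6,10-dienoate F3.
- N–O cleavage and lactonisation (Zn, AcOH–THF; then PPTS, toluene, 60 °C) give (2E,6E)-8-[(2R)-3-hydroxy-4-(4-methylpent-3-en-1-yl)-5-oxooxolan-2-yl]-3,7-dimethylocta-2,6-dien-1-yl acetate F4.
- Mesylation and elimination (MsCl, Et3N, CH2Cl2, 0 °C) give 11.

Step 10. The cerium oxidant or nitrate may attack the three trisubstituted alkenes, and the arene radical cation may dimerise oxidatively, both at the expense of the advanced material. The fallback sets out from 13 and 11 and comes back at 16. It moves ring A to the more easily oxidised 4-methoxyphenol level.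
- Compound 13 is silylated (TBSCl, imidazole, DMF) to (2-bromo-4-methoxy-6-methylphenoxy)(tert-butyl)dimethylsilane F5.
- F5 is coupled with 11 as in step 9 to give (5R)-5-[(2E,6E)-8-{2-[(tert-butyldimethylsilyl)oxy]-5-methoxy-3-methylphenyl}-2,6-dimethylocta-2,6-dien-1-yl]-3-(4-methylpent-3-en-1-yl)furan-2(5H)-one F6.
- Buffered desilylation (Bu4NF, AcOH, THF, 0 °C) gives (5R)-5-[(2E,6E)-8-(2-hydroxy-5-methoxy-3-methylphenyl)-2,6-dimethylocta-2,6-dien-1-yl]-3-(4-methylpent-3-en-1-yl)furan-2(5H)-one F7.
- PhI(OAc)2 in MeCN–H2O at 0 °C (oxidative dearomatisation, loss of methanol from the hemiketal) gives 16.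

Further compounds
F1 | step 9 | tributyl(2,5-dimethoxy-3-methylphenyl)stannane | CCCC[Sn](CCCC)(CCCC)c1cc(OC)cc(C)c1OC
F2 | step 5 | tert-butyl 6-methylhept-5-enoate | CC(C)=CCCCC(=O)OC(C)(C)C
F3 | step 5 | tert-butyl (4R,6E,10E)-12-acetoxy-4-(anilinooxy)-3-hydroxy-6,10-dimethyl-2-(4-methylpent-3-en-1-yl)dodeca-6,10-dienoate (mixture at C2 and C3) | CC(C)=CCCC(C(=O)OC(C)(C)C)C(O)[C@H](ONc1ccccc1)C/C(C)=C/CC/C(C)=C/COC(C)=O
F4 | step 5 | (2E,6E)-8-[(2R)-3-hydroxy-4-(4-methylpent-3-en-1-yl)-5-oxooxolan-2-yl]-3,7-dimethylocta-2,6-dien-1-yl acetate (mixture at C3 and C4 of the lactone) | CC(C)=CCCC1C(O)[C@@H](C/C(C)=C/CC/C(C)=C/COC(C)=O)OC1=O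
F5 | step 10 | (2-bromo-4-methoxy-6-methylphenoxy)(tert-butyl)dimethylsilane | COc1cc(C)c(O[Si](C)(C)C(C)(C)C)c(Br)c1
F6 | step 10 | (5R)-5-[(2E,6E)-8-{2-[(tert-butyldimethylsilyl)oxy]-5-methoxy-3-methylphenyl}-2,6-dimethylocta-2,6-dien-1-yl]-3-(4-methylpent-3-en-1-yl)furan-2(5H)-one | CC(C)=CCCC1=C[C@@H](C/C(C)=C/CC/C(C)=C/Cc2cc(OC)cc(C)c2O[Si](C)(C)C(C)(C)C)OC1=O
F7 | step 10 | (5R)-5-[(2E,6E)-8-(2-hydroxy-5-methoxy-3-methylphenyl)-2,6-dimethylocta-2,6-dien-1-yl]-3-(4-methylpent-3-en-1-yl)furan-2(5H)-one | CC(C)=CCCC1=C[C@@H](C/C(C)=C/CC/C(C)=C/Cc2cc(OC)cc(C)c2O)OC1=O
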